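By 4.5 min the oak run has slowed well below its opening pace, and you can count that slowing in turnovers, each one a target made per free catalyst charged.

| setting | oak | larch | birch | alder |
|---|---|---|---|---|
| substrate | 0.400 M | 0.160 M | 1.20 M | 0.400 M |
| partner | 0.480 M | 0.240 M | 0.480 M | 0.480 M |
| free catalyst | 8.00 × 10⁻⁴ M | 8.00 × 10⁻⁴ M | 8.00 × 10⁻⁴ M | 8.00 × 10⁻⁴ M |
| target |  |  |  | 0.320 M |
| time |  |  |  | 4.5 min |

| run | time / min | [target] / M |
|---|---|---|
| oak run | 0.18 | 0.0129 |
| oak run | 0.40 | 0.0239 |
| oak run | 0.90 | 0.0465 |
| oak run | 2.0 | 0.0820 |
| oak run | 4.5 | 0.1138 |
| larch run | 0.18 | 0.0012 |
| larch run | 0.40 | 0.0032 |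
| larch run | 0.90 | 0.0102 |
| larch run | 2.0 | 0.0196 |
| larch run | 4.5 | 0.0284 |
| birch run | 0.18 | 0.0294 |
| birch run | 0.40 | 0.0657 |
| birch run | 0.90 | 0.1257 |
| birch run | 2.0 | 0.1993 |
| birch run | 4.5 | 0.2352 |

(standard deviation of a reading: 0.001 M)

* the exponent of [partner] in the starting rate at the charge of the oak run (at the point where two percent of the substrate have become target)
* the exponent of [substrate] in the starting rate at the charge of the oak run (at the point where two percent of the substrate have become target) (one fixed amount of target, the same in the runs compared)
* target in the alder run at 4.5 min, as a share of the substrate charged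

- Overall: substrate + partner -> target, with free catalyst as catalyst.
- Constant volume, constant temperature.
- An order is taken over about fifteen percent of the charge, up and down.
- A share of target counts the target that was charged too.

My own reckoning assumes that the forward pace scales with [substrate][partner], ignores [target], and that target is lost by an apparent first-order step. The alder run is then the oak run plus the survivors of its charged target. Counting that charge whole gives a ceiling of 108%.

To tighten it, take the oak opening from the reading at 0.40 min: a turnover frequency of 74.7 /min. Between 2.0 min and 4.5 min the oak run nets 39.7 turnovers, at a mean [target] of 0.0979 M. Reducing [substrate] and [partner] by that mean promises 112 turnovers, an upper estimate of the forward step. The gap gives a high loss constant, 0.237 /min.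

Charging that constant against the mean [target] up to mid-interval overstates the target already lost, 0.0754 M. Removing this from [substrate] and [partner] as well promises 67.6 turnovers and gives a low constant, 0.0911 /min.

The two constants place the share of a target charge surviving 4.5 min between 34.4% and 66.4%. I commit to their mean, 50.4%, the keep share. For the alder run this brackets the answer between 56.0% and 81.6%, and my figure is 68.8%.

The forecast, which says the flask “looks like a reversible reaction approaching” equilibrium, gives 70% (range 66% to 77%), inside my bracket. For the orders it gives 1.7 in [partner] and 0.85 in [substrate].

The flask gives 1.0 in [partner], 1.0 in [substrate] and 73.5% for the alder run.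

    2 free catalyst ⇌ catalyst dimer, settled at all times (83400 /M)
    catalyst dimer + substrate + partner → target + catalyst dimer (894.0 /M²/min)
    partner → lost reagent (0.04740 /min)
    target → decomposed product (0.1284 /min)

The alder run ends at 73.5% instead of 120% through the loss of target to decomposed product, a difference of 46 percentage points. Against my keep share of 50.4%, the last step of the scheme gives a keep share of 56.1%, so 0.180 M of the target charged to the alder run stands at 4.5 min. Carried to the birch run, the same step leaves 0.145 M of the 0.1993 M read at 2.0 min, so of the 0.2352 M read at 4.5 min, the target made after that first reading and still standing is about 0.0902 M.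

All runs were computed for an exercise; noise was put on by code.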